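**Plan**
1. Retrosynthetic cuts (numbering of the tetrahydro-1H,3H-furo[3,4-c]furan-1-one core: C1 carbonyl, O2, C3 syringyl carbon, C3a, C4, O5, C6 guaiacyl carbon, C6a): the two phenol O–Si bonds; the lactone carbonyl C1 back to a methyl acetal; C6a–C6 together with C6–O5 (the vanillin carbon is inserted between the C4 hydroxyl and the enol-ether carbon C6a); then C3–C3a, by retro-electrocyclisation of a 2,3-dihydrofuran to a carbonyl ylide and an aryl vinyl oxirane made from syringaldehyde and a 4-bromocrotonate.
2. Enabling feature: in the lactone ring the atoms C3(aryl)–O2–C1–C6a–C3a, read at the enol-ether level (C1=C6a) with the later C4 as an ester on C3a, are the five atoms of a vinyl carbonyl ylide ArCH=O(+)–CH(−)–CH=CH–CO2R, stabilised at one end by the electron-rich aryl group and at the other by the ester.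
3. Forward order: vinyl oxirane → thermal ring expansion to the dihydrofuran (the later lactone ring, C3–C3a made) → epimerisation to trans and separation of the menthyl diastereomers → reduction to the C4 alcohol → Lewis-acid cyclisation with the vanillin acetal closes the tetrahydrofuran ring → acetal oxidised to the lactone → desilylation.
4. Stereochemistry: C3/C3a trans by thermodynamic epimerisation next to the ester; C6a by the tether (only the cis-fused bicycle can form); C6 aryl exo by equilibration of the benzylic ether; absolute configuration from a (−)-menthyl ester carried through the key step and used to separate the two dihydrofuran antipodes as diastereomers.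

Key step: step 4

Remark on the chemistry: the oxirane opens to a planar carbonyl ylide, so no chirality can be relayed through step 4. An asymmetric epoxidation would therefore be pointless, and a covalent resolving ester is used instead; the diastereomer with the wrong dihydrofuran configuration is removed in step 5. Compounds 3, 4 and 14 are taken as purchased.

Abbreviations in names: ArS = 4-(tert-butyldimethylsilyloxy)-3,5-dimethoxyphenyl; ArG = 4-(tert-butyldimethylsilyloxy)-3-methoxyphenyl; Men = (1R,2S,5R)-5-methyl-2-(propan-2-yl)cyclohexyl [(−)-menthyl].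

Step 1
Reactants: 1 syringaldehyde (4-hydroxy-3,5-dimethoxybenzaldehyde)
Product: 2 4-(tert-butyldimethylsilyloxy)-3,5-dimethoxybenzaldehyde (ArS–CHO)
Conditions: TBSCl, imidazole, DMF, rt
Reagents that add atoms: tert-butyldimethylsilyl chloride, CC(C)(C)[Si](C)(C)Cl
Why: Silyl ether formation masks the acidic phenol before the enolate chemistry of step 3 and leaves a thermally robust, strongly donating aryl group for step 4.

Step 2
Reactants: 3 (E)-4-bromobut-2-enoic acid; 4 (−)-menthol
Product: 5 Men (E)-4-bromobut-2-enoate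
Conditions: DCC, DMAP (5 mol %), CH2Cl2, 0 °C to rt
Reagents that add atoms: none
Why: Steglich esterification puts the later resolving group in place as the ester, the low DMAP loading and temperature keeping the allylic bromide intact.

Step 3
Reactants: 5 Men (E)-4-bromobut-2-enoate; 2 ArS–CHO
Product: 8 Men (E)-3-(3-ArS-oxiran-2-yl)prop-2-enoate (mixture of oxirane stereoisomers), via lithium dienolate 6 (not isolated), via lithium bromohydrin alkoxide 7 (not isolated)
Conditions: LiN(SiMe3)2 added to 5 and 2, THF, −78 °C to rt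
Reagents that add atoms: none
Why: In this vinylogous Darzens condensation the bromodienolate attacks the aldehyde through its γ-carbon and the alkoxide displaces bromide to close the oxirane, whose two centres need no control because step 4 erases them.

Step 4
Reactants: 8 Men (E)-3-(3-ArS-oxiran-2-yl)prop-2-enoate
Product: 10 Men cis-2-ArS-2,3-dihydrofuran-3-carboxylate (pair of diastereomers: 2S,3R plus 2R,3S in the dihydrofuran), via carbonyl ylide 9 (not isolated)
Conditions: toluene (0.02 M), sealed base-washed glass tube, 200 °C; alternatively flash vacuum pyrolysis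
Reagents that add atoms: none
Why: Heating breaks the oxirane C–C bond in a conrotatory four-electron ring opening to carbonyl ylide 9, whose positive end is stabilised by the ArS group and whose negative end is delocalised into the acrylate; the ylide then closes by a six-electron 1,5-electrocyclisation that joins the aryl-bearing carbon (C3 of the target) to the ester-bearing carbon (C3a of the target). The closest known reaction type is the thermal vinyl oxirane to 2,3-dihydrofuran rearrangement of aryl oxiranyl acrylates. The dihydrofuran ring (the later lactone ring) closes in a thermally allowed disrotatory mode over the five atoms C–O–C–C–C, a pericyclic closure to which no Baldwin restriction applies. The two new stereocentres arise together in this closure: with the aryl group and the ester both pointing outwards on the U-shaped ylide they should end up cis (orbital-symmetry control, corrected at C3a in step 5), whereas the absolute sense is not controlled, because 9 is planar and the menthyl group is remote, so both dihydrofuran antipodes are expected in about equal amounts as a pair of menthyl diastereomers. The step needs C–C instead of C–O cleavage of the oxirane, which the donor aryl/acceptor acrylate substitution and acid-free glass should secure, and it needs the ester-bearing alkene carbon as partner of the ylide terminus, which the E-acrylate geometry fixes.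

Step 5
Reactants: 10 Men cis-2-ArS-2,3-dihydrofuran-3-carboxylate (pair of diastereomers)
Product: 12 Men (2S,3S)-2-ArS-2,3-dihydrofuran-3-carboxylate (trans; single diastereomer after separation), via trans diastereomer pair 11 (not isolated)
Conditions: DBU (0.3 equiv), toluene, rt; then crystallisation or chromatography of the crude trans pair
Reagents that add atoms: none
Why: Base-mediated epimerisation next to the ester through its dienolate should move the ester trans to the aryl group in both diastereomers (thermodynamic control) to give the trans pair 11, from which the (2S,3S) diastereomer 12 is taken by a resolution through the covalently bound menthyl group (configuration assignable by crystallography against the menthyl centres), while the (2R,3R) diastereomer stays in the mother liquor or the other fraction and is set aside.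

Step 6
Reactants: 12 Men (2S,3S)-2-ArS-2,3-dihydrofuran-3-carboxylate
Product: 13 [(2S,3R)-2-ArS-2,3-dihydrofuran-3-yl]methanol
Conditions: i-Bu2AlH (2.5 equiv), CH2Cl2, −78 to 0 °C
Reagents that add atoms: none
Why: Ester reduction with a dialkylaluminium hydride gives the primary alcohol and releases menthol, while the enol ether and both stereocentres of the dihydrofuran are inert to the reagent (the descriptor at C3 changes only through the priority rules).

Step 7
Reactants: 14 4-(tert-butyldimethylsilyloxy)-3-methoxybenzaldehyde (ArG–CHO)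
Product: 15 tert-butyl[4-(dimethoxymethyl)-2-methoxyphenoxy]dimethylsilane (ArG–CH(OMe)2)
Conditions: HC(OMe)3, MeOH, PPTS (cat.), rt
Reagents that add atoms: methanol, CO; trimethyl orthoformate, COC(OC)OC
Why: Acid-catalysed acetalisation driven by the orthoformate as water scavenger gives the oxocarbenium precursor, the aryl silyl ether tolerating the mild acid.

Step 8
Reactants: 13 [(2S,3R)-2-ArS-2,3-dihydrofuran-3-yl]methanol; 15 ArG–CH(OMe)2
Product: 18 (1R,3S,3aR,6S,6aS)-6-ArG-3-ArS-1-methoxytetrahydro-1H,3H-furo[3,4-c]furan, via mixed acetal 16 (not isolated), via oxocarbenium triflate 17 (not isolated)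
Conditions: Me3SiOTf (0.3 equiv), CH2Cl2, −78 °C, then warming to 0 °C
Reagents that add atoms: none
Why: Transacetalisation and ionisation give an oxocarbenium ion tethered through O5–C4 to C3a, which the nucleophilic enol-ether carbon C6a attacks in a Prins-type (intramolecular oxocarbenium/enol ether) cyclisation that can only deliver the cis-fused ring, the cation left at C1 being trapped by methanol on the convex face, and warming is expected to equilibrate the new benzylic centre C6 by reversible ionisation to the exo-aryl isomer.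

Step 9
Reactants: 18 (1R,3S,3aR,6S,6aS)-6-ArG-3-ArS-1-methoxytetrahydro-1H,3H-furo[3,4-c]furan
Product: 20 (3S,3aR,6S,6aS)-6-ArG-3-ArS-tetrahydro-1H,3H-furo[3,4-c]furan-1-one, via lactol 19 (not isolated)
Conditions: CrO3, H2SO4, H2O/acetone, 0 °C
Reagents that add atoms: water, O
Why: Jones oxidation hydrolyses the methyl acetal to the lactol and oxidises it with hexavalent chromium to the γ-lactone, the four stereocentres being untouched (C6a, now next to the carbonyl, stays cis because a trans-fused bicycle is too strained).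

Step 10
Reactants: 20 (3S,3aR,6S,6aS)-6-ArG-3-ArS-tetrahydro-1H,3H-furo[3,4-c]furan-1-one
Product: 21 (3S,3aR,6S,6aS)-6-(4-hydroxy-3-methoxyphenyl)-3-(4-hydroxy-3,5-dimethoxyphenyl)tetrahydro-1H,3H-furo[3,4-c]furan-1-one (target)
Conditions: Bu4NF, AcOH (1:1), THF, 0 °C
Reagents that add atoms: none
Why: Fluoride-mediated desilylation frees both phenols, the acetic acid buffer keeping them protonated so that no quinone methide can form by expulsion of the benzylic carboxylate or ether oxygen and epimerise C3 or C6.

**Compound list** (mixtures are written as dot-separated SMILES; centres that are erased or immaterial in the next step are left undefined where stated)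

1 | syringaldehyde, 4-hydroxy-3,5-dimethoxybenzaldehyde | COc1cc(C=O)cc(OC)c1O | starting material
2 | 4-(tert-butyldimethylsilyloxy)-3,5-dimethoxybenzaldehyde | COc1cc(C=O)cc(OC)c1O[Si](C)(C)C(C)(C)C | intermediate
3 | (E)-4-bromobut-2-enoic acid | OC(=O)/C=C/CBr | starting material
4 | (−)-menthol, (1R,2S,5R)-5-methyl-2-(propan-2-yl)cyclohexan-1-ol | CC(C)[C@@H]1CC[C@@H](C)C[C@H]1O | starting material
5 | Men (E)-4-bromobut-2-enoate | CC(C)[C@@H]1CC[C@@H](C)C[C@H]1OC(=O)/C=C/CBr | intermediate
6 | lithium dienolate of 5 (enolate geometry undefined) | CC(C)[C@@H]1CC[C@@H](C)C[C@H]1OC([O-])=CC=CBr.[Li+] | intermediate (not isolated)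
7 | lithium alkoxide of Men (E)-4-bromo-5-hydroxy-5-ArS-pent-2-enoate (both new centres undefined) | CC(C)[C@@H]1CC[C@@H](C)C[C@H]1OC(=O)/C=C/C(Br)C([O-])c2cc(OC)c(O[Si](C)(C)C(C)(C)C)c(OC)c2.[Li+] | intermediate (not isolated)
8 | Men (E)-3-(3-ArS-oxiran-2-yl)prop-2-enoate (oxirane carbons undefined: cis/trans mixture, all isomers converge in step 4) | CC(C)[C@@H]1CC[C@@H](C)C[C@H]1OC(=O)/C=C/C2OC2c3cc(OC)c(O[Si](C)(C)C(C)(C)C)c(OC)c3 | intermediate
9 | carbonyl ylide ArS–CH=O(+)–CH(−)–CH=CH–CO2Men | CC(C)[C@@H]1CC[C@@H](C)C[C@H]1OC(=O)/C=C/[CH-][O+]=Cc2cc(OC)c(O[Si](C)(C)C(C)(C)C)c(OC)c2 | intermediate (not isolated)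
10 | Men cis-2-ArS-2,3-dihydrofuran-3-carboxylate, pair of diastereomers with (2S,3R) and (2R,3S) dihydrofuran configuration | CC(C)[C@@H]1CC[C@@H](C)C[C@H]1OC(=O)[C@@H]2C=CO[C@@H]2c3cc(OC)c(O[Si](C)(C)C(C)(C)C)c(OC)c3.CC(C)[C@@H]1CC[C@@H](C)C[C@H]1OC(=O)[C@H]2C=CO[C@H]2c3cc(OC)c(O[Si](C)(C)C(C)(C)C)c(OC)c3 | intermediate
11 | Men trans-2-ArS-2,3-dihydrofuran-3-carboxylate, pair of diastereomers with (2S,3S) and (2R,3R) dihydrofuran configuration (crude, before separation) | CC(C)[C@@H]1CC[C@@H](C)C[C@H]1OC(=O)[C@H]2C=CO[C@@H]2c3cc(OC)c(O[Si](C)(C)C(C)(C)C)c(OC)c3.CC(C)[C@@H]1CC[C@@H](C)C[C@H]1OC(=O)[C@@H]2C=CO[C@H]2c3cc(OC)c(O[Si](C)(C)C(C)(C)C)c(OC)c3 | intermediate (not isolated)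
12 | Men (2S,3S)-2-ArS-2,3-dihydrofuran-3-carboxylate (trans) | CC(C)[C@@H]1CC[C@@H](C)C[C@H]1OC(=O)[C@H]2C=CO[C@@H]2c3cc(OC)c(O[Si](C)(C)C(C)(C)C)c(OC)c3 | intermediate
13 | [(2S,3R)-2-ArS-2,3-dihydrofuran-3-yl]methanol | OC[C@H]1C=CO[C@@H]1c2cc(OC)c(O[Si](C)(C)C(C)(C)C)c(OC)c2 | intermediate
14 | 4-(tert-butyldimethylsilyloxy)-3-methoxybenzaldehyde | COc1cc(C=O)ccc1O[Si](C)(C)C(C)(C)C | starting material
15 | tert-butyl[4-(dimethoxymethyl)-2-methoxyphenoxy]dimethylsilane | COc1cc(C(OC)OC)ccc1O[Si](C)(C)C(C)(C)C | intermediate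
16 | mixed acetal ArG–CH(OMe)–O–CH2–[(2S,3R)-2-ArS-2,3-dihydrofuran-3-yl] (acetal carbon undefined) | COc1cc(C(OC)OC[C@H]2C=CO[C@@H]2c3cc(OC)c(O[Si](C)(C)C(C)(C)C)c(OC)c3)ccc1O[Si](C)(C)C(C)(C)C | intermediate (not isolated)
17 | oxocarbenium triflate ArG–CH=O(+)–CH2–[(2S,3R)-2-ArS-2,3-dihydrofuran-3-yl] | FC(F)(F)S(=O)(=O)[O-].COc1cc(C=[O+]C[C@H]2C=CO[C@@H]2c3cc(OC)c(O[Si](C)(C)C(C)(C)C)c(OC)c3)ccc1O[Si](C)(C)C(C)(C)C | intermediate (not isolated)
18 | (1R,3S,3aR,6S,6aS)-6-ArG-3-ArS-1-methoxytetrahydro-1H,3H-furo[3,4-c]furan (exo-methoxy anomer shown; the anomer ratio is immaterial) | COc1cc([C@H]2OC[C@H]3[C@@H]2[C@H](OC)O[C@@H]3c2cc(OC)c(O[Si](C)(C)C(C)(C)C)c(OC)c2)ccc1O[Si](C)(C)C(C)(C)C | intermediate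
19 | (3S,3aR,6S,6aS)-6-ArG-3-ArS-tetrahydro-1H,3H-furo[3,4-c]furan-1-ol (lactol, C1 undefined) | COc1cc([C@H]2OC[C@H]3[C@@H]2C(O)O[C@@H]3c2cc(OC)c(O[Si](C)(C)C(C)(C)C)c(OC)c2)ccc1O[Si](C)(C)C(C)(C)C | intermediate (not isolated)
20 | (3S,3aR,6S,6aS)-6-ArG-3-ArS-tetrahydro-1H,3H-furo[3,4-c]furan-1-one | COc1cc([C@H]2OC[C@H]3[C@@H]2C(=O)O[C@@H]3c2cc(OC)c(O[Si](C)(C)C(C)(C)C)c(OC)c2)ccc1O[Si](C)(C)C(C)(C)C | intermediate
21 | (3S,3aR,6S,6aS)-6-(4-hydroxy-3-methoxyphenyl)-3-(4-hydroxy-3,5-dimethoxyphenyl)tetrahydro-1H,3H-furo[3,4-c]furan-1-one | COc1cc([C@H]2OC[C@H]3[C@@H]2C(=O)O[C@@H]3c2cc(OC)c(O)c(OC)c2)ccc1O | target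

**Totals**
Total step count: 10. Longest linear sequence: 8 steps (steps 1 or 2, then 3, 4, 5, 6, 8, 9, 10).

**Steps most likely to fail**

Step 4. The risk is acid-promoted ionisation of the oxirane C–O bond of the electron-rich aryl oxirane (isomerisation to carbonyl compounds) or thermal decomposition before the C–C bond opens. The fallback sets out from 2 and comes back at 11; it makes the C3–C3a bond by an intermolecular aldol reaction and closes the ring through oxygen. Aldehyde 2 is condensed with succinic anhydride (ZnCl2, Et3N, CH2Cl2); aldol addition of the anhydride enolate and lactonisation should give, after equilibration, racemic trans-2-ArS-5-oxotetrahydrofuran-3-carboxylic acid F1. Steglich esterification with 4 gives the menthyl esters F2. i-Bu2AlH (1 equiv, −78 °C) should reduce the lactone carbonyl, which is more reactive than the hindered ester, to the lactols F3. MsCl/Et3N then dehydrates the lactol to the enol ether, which gives the trans pair 11, separated as in step 5.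

Step 5. The risk is insufficient discrimination of the two trans diastereomers on crystallisation or chromatography, possibly aggravated by base-induced migration of the ring double bond into conjugation with the ester. The fallback sets out from the unseparated trans pair 11 and comes back at 13. Reduction with i-Bu2AlH as in step 6 gives the racemic alcohol, that is 13 together with its enantiomer [(2R,3S)-2-ArS-2,3-dihydrofuran-3-yl]methanol F4. The enantiomers are then separated by preparative chromatography on a chiral stationary phase (cellulose tris(3,5-dimethylphenylcarbamate)).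

Step 8. The risk is ring closure under kinetic control with the ArG group on the concave face and no equilibration of the benzylic centre under the Lewis-acid conditions. The fallback sets out from 13 and 15 and comes back at 20. The cyclisation is kept at −78 °C and the 6-epimeric acetal (1R,3S,3aR,6R,6aS)-6-ArG-3-ArS-1-methoxytetrahydro-1H,3H-furo[3,4-c]furan F5 is taken on. Jones oxidation through the 6-epimeric lactol F6 gives the 6-epimeric lactone (3S,3aR,6R,6aS)-6-ArG-3-ArS-tetrahydro-1H,3H-furo[3,4-c]furan-1-one F7. CF3CO2H in CH2Cl2 then ionises the C6–O5 bond to the benzylic cation stabilised by the para oxygen, and reclosure by the C4 hydroxyl (ring opening and ring closure of the SN1 type) should give the exo isomer 20.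

**Further compounds**
F1 | step 4 | racemic trans-2-ArS-5-oxotetrahydrofuran-3-carboxylic acid, (2S,3S) and (2R,3R) | OC(=O)[C@H]1CC(=O)O[C@@H]1c2cc(OC)c(O[Si](C)(C)C(C)(C)C)c(OC)c2.OC(=O)[C@@H]1CC(=O)O[C@H]1c2cc(OC)c(O[Si](C)(C)C(C)(C)C)c(OC)c2
F2 | step 4 | Men trans-2-ArS-5-oxotetrahydrofuran-3-carboxylate, (2S,3S) and (2R,3R) lactone diastereomers | CC(C)[C@@H]1CC[C@@H](C)C[C@H]1OC(=O)[C@H]2CC(=O)O[C@@H]2c3cc(OC)c(O[Si](C)(C)C(C)(C)C)c(OC)c3.CC(C)[C@@H]1CC[C@@H](C)C[C@H]1OC(=O)[C@@H]2CC(=O)O[C@H]2c3cc(OC)c(O[Si](C)(C)C(C)(C)C)c(OC)c3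
F3 | step 4 | Men trans-2-ArS-5-hydroxytetrahydrofuran-3-carboxylate (lactols, C5 undefined), (2S,3S) and (2R,3R) diastereomers | CC(C)[C@@H]1CC[C@@H](C)C[C@H]1OC(=O)[C@H]2CC(O)O[C@@H]2c3cc(OC)c(O[Si](C)(C)C(C)(C)C)c(OC)c3.CC(C)[C@@H]1CC[C@@H](C)C[C@H]1OC(=O)[C@@H]2CC(O)O[C@H]2c3cc(OC)c(O[Si](C)(C)C(C)(C)C)c(OC)c3
F4 | step 5 | [(2R,3S)-2-ArS-2,3-dihydrofuran-3-yl]methanol (enantiomer of 13) | OC[C@@H]1C=CO[C@H]1c2cc(OC)c(O[Si](C)(C)C(C)(C)C)c(OC)c2
F5 | step 8 | (1R,3S,3aR,6R,6aS)-6-ArG-3-ArS-1-methoxytetrahydro-1H,3H-furo[3,4-c]furan (6-epimer of 18) | COc1cc([C@@H]2OC[C@H]3[C@@H]2[C@H](OC)O[C@@H]3c2cc(OC)c(O[Si](C)(C)C(C)(C)C)c(OC)c2)ccc1O[Si](C)(C)C(C)(C)C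
F6 | step 8 | (3S,3aR,6R,6aS)-6-ArG-3-ArS-tetrahydro-1H,3H-furo[3,4-c]furan-1-ol (6-epimeric lactol, C1 undefined) | COc1cc([C@@H]2OC[C@H]3[C@@H]2C(O)O[C@@H]3c2cc(OC)c(O[Si](C)(C)C(C)(C)C)c(OC)c2)ccc1O[Si](C)(C)C(C)(C)C
F7 | step 8 | (3S,3aR,6R,6aS)-6-ArG-3-ArS-tetrahydro-1H,3H-furo[3,4-c]furan-1-one (6-epimer of 20) | COc1cc([C@@H]2OC[C@H]3[C@@H]2C(=O)O[C@@H]3c2cc(OC)c(O[Si](C)(C)C(C)(C)C)c(OC)c2)ccc1O[Si](C)(C)C(C)(C)C
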